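**Retrosynthetic overview**

1. Numbering used below: C1 lactone C=O, C2 CH2, C3 HC–OO, C4 C(CH3)–O, C5 CH2, C6 C(CH3)(10-phenyldecyl)–OO. The last disconnections are C5–H and C4–O(lactone): hydrodeiodination and iodolactonisation of the Δ4,5 dihydrodioxine acid 14, the acid-to-alkene lactonisation presumed to close the lactone in the biogenesis of this skeleton.
2. Key disconnection C4–C5, taken at the alkene oxidation level: ring-closing metathesis of the peroxide-bridged diene acid 13 (isopropenyl on C3, vinyl on C6) closes the six-membered peroxide ring. The extra unsaturation is removed again in steps 9 and 10.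
3. Feature that makes this possible: C3 and C6, the two carbons carrying the O–O bridge of the 1,2-dioxane ring, flank C4–C5. The seco compound is therefore a bis-allylic dialkyl peroxide whose forming bond lies between two plain alkenes and needs no base, reductant or cation. Afterwards the acetic acid arm on C3 can reach C4 only on its own face, which fixes the cis fusion of the lactone ring.
4. Peroxide bridge: C6–OO by invertive perhydrolysis of (R)-epoxide 6 (stereocentre from (S)-2-methylglycidol 1, chain from Grignard reagent 3). C3–OO and C2–C3 come through the temporary 1,2,4-trioxane 9, opened at C3 by a silyl ketene acetal; both C3 epimers form and the unwanted series is removed at 15.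
5. Order of ring formation: oxirane (6) → temporary 1,2,4-trioxane (9, opened in step 5) → 3,6-dihydro-1,2-dioxine (14, key step) → γ-lactone (15, then 16).

Key step: step 8

Assumptions: 1, 2 and 8 are purchased; salts that are only protonated on aqueous work-up (magnesium alkoxides, carboxylates) are not numbered; the perhydrolysis in step 3 is taken to proceed with inversion at the quaternary carbon, and the enantiomeric purity of 7 should be assayed because it fixes that of 16.

**Route**

Step 1
Reactants: 1 (S)-2-methylglycidol, [(2S)-2-methyloxiran-2-yl]methanol; 2 (9-bromononyl)benzene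
Product: 4 (R)-2-methyl-12-phenyldodecane-1,2-diol, via Grignard reagent 3 (not isolated)
Conditions: 2 (2.3 equiv), Mg, THF, rt; then CuI (10 mol %), 1, THF, −30 → 0 °C; H2O work-up
Reagents that add atoms: none
Why: Copper-catalysed opening of a 2,2-disubstituted epoxide by a primary Grignard reagent takes place at the unsubstituted CH2 carbon, so no bond to the quaternary stereocentre of 1 is touched (the descriptor changes from S to R only because the CIP ranks change), the free hydroxyl of 1 simply consuming one equivalent of 3.

Step 2
Reactants: 4 (R)-2-methyl-12-phenyldodecane-1,2-diol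
Product: 6 (R)-2-methyl-2-(10-phenyldecyl)oxirane, via primary tosylate 5 (not isolated)
Conditions: TsCl (1.05 equiv), pyridine, CH2Cl2, 0 °C → rt; then K2CO3 (3 equiv), MeOH, rt
Reagents that add atoms: none
Why: Selective sulfonylation of the primary hydroxyl and intramolecular Williamson etherification (3-exo-tet displacement by the tertiary alkoxide) rebuild an oxirane without breaking any bond at the stereocentre, which stays R.

Step 3
Reactants: 6 (R)-2-methyl-2-(10-phenyldecyl)oxirane
Product: 7 (S)-2-hydroperoxy-2-methyl-12-phenyldodecan-1-ol
Conditions: anhydrous H2O2 in Et2O (excess), H3PMo12O40 (phosphomolybdic acid, 3 mol %), 0 °C → rt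
Reagents that add atoms: hydrogen peroxide, OO
Why: Acid-catalysed perhydrolysis of a 2,2-disubstituted oxirane with anhydrous H2O2 and a heteropolyacid places the hydroperoxide on the more substituted carbon in a borderline SN2 opening, which should go with inversion and turn (R)-6 into (S)-7, the configuration needed at C6.

Step 4
Reactants: 7 (S)-2-hydroperoxy-2-methyl-12-phenyldodecan-1-ol; 8 methacrolein dimethyl acetal (3,3-dimethoxy-2-methylprop-1-ene)
Product: 9 (6S)-6-methyl-6-(10-phenyldecyl)-3-(prop-1-en-2-yl)-1,2,4-trioxane (either configuration at the acetal carbon C3)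
Conditions: 8 (1.5 equiv), pyridinium p-toluenesulfonate (10 mol %), 4 Å molecular sieves, CH2Cl2, rt
Reagents that add atoms: none
Why: Acid-catalysed transacetalisation of a β-hydroxy hydroperoxide with an aldehyde acetal is the classical 1,2,4-trioxane synthesis; it masks OOH and OH together and puts C3 in place at the peroxyacetal oxidation level, the new acetal centre being of no consequence because it is ionised in step 5.

Step 5
Reactants: 9 (6S)-6-methyl-6-(10-phenyldecyl)-3-(prop-1-en-2-yl)-1,2,4-trioxane
Product: 11 (3R)-3-{[(2S)-1-hydroxy-2-methyl-12-phenyldodecan-2-yl]peroxy}-4-methylpent-4-enoic acid, via bis-silyl adduct 10 (not isolated)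
Conditions: CH2=C(OSiMe3)2 (2 equiv), Me3SiOTf (10 mol %), CH2Cl2, −78 °C; then 1 M HCl, THF, 0 °C
Reagents that add atoms: 1,1-bis(trimethylsilyloxy)ethene, C=C(O[Si](C)(C)C)O[Si](C)(C)C
Why: Lewis-acid-mediated substitution of a peroxyacetal by a silyl ketene acetal (Mukaiyama-type addition to a peroxycarbenium ion): silylation of the more basic ether oxygen opens the trioxane to an allyl-stabilised peroxycarbenium ion that is captured at C3, forming C2–C3 and freeing the C5 oxygen, but the remote C6 centre (methyl against a long chain) offers no useful facial bias, so 11 is expected together with its 3S epimer in comparable amount, the pair being carried on and separated at 15.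

Step 6
Reactants: 11 (3R)-3-{[(2S)-1-hydroxy-2-methyl-12-phenyldodecan-2-yl]peroxy}-4-methylpent-4-enoic acid
Product: 12 (3R)-4-methyl-3-{[(2S)-2-methyl-1-oxo-12-phenyldodecan-2-yl]peroxy}pent-4-enoic acid
Conditions: Dess–Martin periodinane (1.3 equiv), CH2Cl2, 0 °C → rt
Reagents that add atoms: none
Why: Dess–Martin oxidation runs under neutral to weakly acidic conditions that dialkyl peroxides, the carboxylic acid and the alkene tolerate, and the aldehyde formed has no α-hydrogen, so it can neither enolise nor epimerise C6.

Step 7
Reactants: 12 (3R)-4-methyl-3-{[(2S)-2-methyl-1-oxo-12-phenyldodecan-2-yl]peroxy}pent-4-enoic acid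
Product: 13 (3R)-4-methyl-3-{[(3S)-3-methyl-13-phenyltridec-1-en-3-yl]peroxy}pent-4-enoic acid
Conditions: Ph3PCH3Br (2.6 equiv), KN(SiMe3)2 (2.5 equiv), THF, 0 °C; then 12, −78 → 0 °C; 1 M HCl work-up
Reagents that add atoms: methyltriphenylphosphonium bromide, C[P+](c1ccccc1)(c1ccccc1)c1ccccc1.[Br-]
Why: Wittig methylenation of a non-enolisable aldehyde; the first equivalent of ylide converts the acid into its carboxylate, which shields C2–H from deprotonation and so suppresses β-elimination of the peroxide, and dialkyl peroxides are compatible with phosphorus ylides at low temperature.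

Step 8
Reactants: 13 (3R)-4-methyl-3-{[(3S)-3-methyl-13-phenyltridec-1-en-3-yl]peroxy}pent-4-enoic acid
Product: 14 2-[(3R,6S)-4,6-dimethyl-6-(10-phenyldecyl)-3,6-dihydro-1,2-dioxin-3-yl]acetic acid
Conditions: second-generation Hoveyda–Grubbs catalyst RuCl2(H2IMes)(=CH-C6H4-2-OiPr) (5 mol %), toluene (5 mM), 60 °C, argon sparge
Reagents that add atoms: none
Why: Ring-closing olefin metathesis through metallacyclobutanes: the ruthenium alkylidene loads on the monosubstituted vinyl group (C5), adds intramolecularly across the 1,1-disubstituted C4 alkene and cycloreverts, which forms the C4=C5 bond and releases ethene. The closest known reaction type is ring-closing metathesis to trisubstituted six-membered cycloalkenes next to a fully substituted allylic carbon, together with the known tolerance of ruthenium alkylidenes for dialkyl peroxides in olefin metathesis. The 3,6-dihydro-1,2-dioxine ring is closed as a six-membered ring with an endocyclic trisubstituted alkene, the two olefins being held close by the short C3–O–O–C6 bridge, its gauche preference and the gem-disubstitution at C6. No stereocentre is created and C3 and C6 are untouched because no bond to them is made or broken; the configuration at C4 is deliberately left to step 9. The step needs ring closure to win over oligomerisation, and metathesis to win over metal-induced O–O cleavage or isomerisation at the allylic C3–H; high dilution with removal of ethene, a phosphine-free catalyst and the absence of any hydroperoxide or strained peroxide in 13 should secure both.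

Step 9
Reactants: 14 2-[(3R,6S)-4,6-dimethyl-6-(10-phenyldecyl)-3,6-dihydro-1,2-dioxin-3-yl]acetic acid
Product: 15 (3S,4R,4aS,7aR)-4-iodo-3,4a-dimethyl-3-(10-phenyldecyl)-3,4,4a,7a-tetrahydrofuro[3,2-c][1,2]dioxin-6(7H)-one
Conditions: I2 (3 equiv), NaHCO3, MeCN/H2O, 0 °C, dark; chromatography
Reagents that add atoms: iodine, II
Why: Iodolactonisation: the carboxylate attacks the more substituted alkene carbon C4 in a 5-exo mode anti to the iodonium ion, and since it is tethered through C3 it can only reach the face of C4 on which the C3 arm sits, which sets C4 with the cis ring fusion (C4–O syn to C2, iodine trans at C5); in the rigid bicycle the diastereomer derived from the 3S epimer is removed by chromatography.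

Step 10
Reactants: 15 (3S,4R,4aS,7aR)-4-iodo-3,4a-dimethyl-3-(10-phenyldecyl)-3,4,4a,7a-tetrahydrofuro[3,2-c][1,2]dioxin-6(7H)-one
Product: 16 (3S,4aR,7aR)-3,4a-dimethyl-3-(10-phenyldecyl)-3,4,4a,7a-tetrahydrofuro[3,2-c][1,2]dioxin-6(7H)-one
Conditions: Bu3SnH (2 equiv), Et3B (0.2 equiv), trace air, toluene, 0 °C
Reagents that add atoms: none
Why: Radical hydrodeiodination removes the iodine that served to bring oxygen to C4; hydrogen transfer from the stannane to the C5 radical is expected to outrun attack of this radical on the neighbouring O–O bond, as is known for iodides of this bicyclic type, and no stereocentre is touched.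

**Compound list**

1 | (S)-2-methylglycidol, [(2S)-2-methyloxiran-2-yl]methanol | C[C@]1(CO)CO1 | starting material
2 | (9-bromononyl)benzene | BrCCCCCCCCCc1ccccc1 | starting material
3 | (9-phenylnonyl)magnesium bromide | Br[Mg]CCCCCCCCCc1ccccc1 | intermediate
4 | (R)-2-methyl-12-phenyldodecane-1,2-diol | C[C@](O)(CO)CCCCCCCCCCc1ccccc1 | intermediate
5 | (R)-2-hydroxy-2-methyl-12-phenyldodecyl 4-methylbenzenesulfonate | C[C@](O)(COS(=O)(=O)c1ccc(C)cc1)CCCCCCCCCCc1ccccc1 | intermediate
6 | (R)-2-methyl-2-(10-phenyldecyl)oxirane | C[C@@]1(CCCCCCCCCCc2ccccc2)CO1 | intermediate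
7 | (S)-2-hydroperoxy-2-methyl-12-phenyldodecan-1-ol | C[C@](OO)(CCCCCCCCCCc1ccccc1)CO | intermediate
8 | methacrolein dimethyl acetal (3,3-dimethoxy-2-methylprop-1-ene) | COC(OC)C(C)=C | starting material
9 | (6S)-6-methyl-6-(10-phenyldecyl)-3-(prop-1-en-2-yl)-1,2,4-trioxane (either configuration at C3) | C[C@]1(CCCCCCCCCCc2ccccc2)COC(C(C)=C)OO1 | intermediate
10 | trimethylsilyl (3R)-4-methyl-3-({(2S)-2-methyl-12-phenyl-1-[(trimethylsilyl)oxy]dodecan-2-yl}peroxy)pent-4-enoate | C[C@@](CO[Si](C)(C)C)(CCCCCCCCCCc1ccccc1)OO[C@H](CC(=O)O[Si](C)(C)C)C(C)=C | intermediate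
11 | (3R)-3-{[(2S)-1-hydroxy-2-methyl-12-phenyldodecan-2-yl]peroxy}-4-methylpent-4-enoic acid | C[C@@](CO)(CCCCCCCCCCc1ccccc1)OO[C@H](CC(=O)O)C(C)=C | intermediate
12 | (3R)-4-methyl-3-{[(2S)-2-methyl-1-oxo-12-phenyldodecan-2-yl]peroxy}pent-4-enoic acid | C[C@@](C=O)(CCCCCCCCCCc1ccccc1)OO[C@H](CC(=O)O)C(C)=C | intermediate
13 | (3R)-4-methyl-3-{[(3S)-3-methyl-13-phenyltridec-1-en-3-yl]peroxy}pent-4-enoic acid | C[C@@](C=C)(CCCCCCCCCCc1ccccc1)OO[C@H](CC(=O)O)C(C)=C | intermediate
14 | 2-[(3R,6S)-4,6-dimethyl-6-(10-phenyldecyl)-3,6-dihydro-1,2-dioxin-3-yl]acetic acid | C[C@]1(CCCCCCCCCCc2ccccc2)C=C(C)[C@@H](CC(=O)O)OO1 | intermediate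
15 | (3S,4R,4aS,7aR)-4-iodo-3,4a-dimethyl-3-(10-phenyldecyl)-3,4,4a,7a-tetrahydrofuro[3,2-c][1,2]dioxin-6(7H)-one | C[C@]1(CCCCCCCCCCc2ccccc2)[C@H](I)[C@@]2(C)OC(=O)C[C@H]2OO1 | intermediate
16 | (3S,4aR,7aR)-3,4a-dimethyl-3-(10-phenyldecyl)-3,4,4a,7a-tetrahydrofuro[3,2-c][1,2]dioxin-6(7H)-one | C[C@]1(CCCCCCCCCCc2ccccc2)C[C@@]2(C)OC(=O)C[C@H]2OO1 | target

**Step count and risks**

Total step count: 10. Longest linear sequence: 10 steps (1 → 16; 2 and 8 enter as purchased materials).

Step 5. What may go wrong: ionisation of the trioxane at the C3–OO bond instead of the C3–O4 bond, which would sever the peroxide link, or capture of the allyl-type cation at its terminal carbon instead of C3. Fallback: the C3–O–O–C6 link is made in the opposite direction, by epoxide opening. Schenck ene reaction of purchased 4-methylpent-3-enoic acid with singlet oxygen (tetraphenylporphyrin, O2, hν, CH2Cl2) should give racemic 3-hydroperoxy-4-methylpent-4-enoic acid F1. Its hydroperoxide group opens epoxide 6 at the quaternary carbon under H3PMo12O40 catalysis, with the invertive course of step 3, to give 11 and its C3 epimer directly. The fallback sets out from 6 and comes back to the route at 11.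

Step 8. What may go wrong: slow loading of the ruthenium alkylidene on the vinyl group beside the fully substituted peroxide carbon, so that catalyst decay and metal-induced isomerisation of the allylic peroxide compete with ring closure. Fallback: relay ring-closing metathesis. Aldehyde 12 is olefinated instead with the ylide from [2-(allyloxy)ethyl]triphenylphosphonium bromide to give the relay triene (3R)-4-methyl-3-({(2Z,4S)-4-methyl-14-phenyl-1-[(prop-2-en-1-yl)oxy]tetradec-2-en-4-yl}peroxy)pent-4-enoic acid F2. The catalyst then loads on the unhindered allyl ether terminus, closes to 2,5-dihydrofuran and is thereby delivered to C5, from where it closes onto the isopropenyl group. The fallback sets out from 12 and comes back at 14.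

Step 10. What may go wrong: attack of the C5 radical or of the stannyl radical on the adjacent O–O bond (oxirane formation with loss of the peroxide) before hydrogen transfer. Fallback: the iodide is avoided altogether by direct Brønsted-acid-mediated Markovnikov hydrolactonisation of acid 14 (catalytic CF3SO3H, CH2Cl2, −20 °C). Protonation at C5 gives the tertiary C4 cation, which is trapped by the C3 acetic acid arm on its own face; the C3-epimeric series is then separated at the stage of 16. The fallback sets out from 14 and comes back at 16; no new compound is involved.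

Further compounds
F1 | step 5 | 3-hydroperoxy-4-methylpent-4-enoic acid (racemic) | OC(=O)CC(OO)C(C)=C
F2 | step 8 | (3R)-4-methyl-3-({(2Z,4S)-4-methyl-14-phenyl-1-[(prop-2-en-1-yl)oxy]tetradec-2-en-4-yl}peroxy)pent-4-enoic acid | C[C@@](/C=C\COCC=C)(CCCCCCCCCCc1ccccc1)OO[C@H](CC(=O)O)C(C)=C
F0 | step 10 | none | none
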